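Readings and results are simulated with constants of no real substance, and the scatter is random.

Time first: at 2.00 min the oak run holds hardly any substrate (0.6%), yet its target stands at 5.9% as late as 25.0 min. So you want to know who takes the substrate in those first minutes.

| setting | oak | maple | cedar | red | amber | grey | teal |
|---|---|---|---|---|---|---|---|
| substrate | 0.051 M | 0.051 M | 0.051 M | 0.051 M | 0.051 M | 0.051 M | 0.051 M |
| coupling partner | 4 equiv | 2.7 equiv | 6 equiv | 4.00 equiv | 4.00 equiv (fed, over 30 min) | 4.00 equiv | 4.00 equiv (in portions, 4, over 30 min) |
| second reagent | 1.5 equiv | 1.5 equiv | 1.5 equiv | 1.50 equiv | 1.50 equiv | 1.50 equiv (fed, over 30 min) | 1.50 equiv |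
| third reagent | 1.05 equiv | 1.05 equiv | 1.05 equiv | 1.05 equiv | 1.05 equiv | 1.05 equiv | 1.05 equiv |
| protic impurity | 0.0255 M | 0.0255 M | 0.0255 M | 0.0255 M | 0.0255 M | 0.0255 M | 0.0255 M |
| remark | run made earlier | run made earlier | run made earlier | everything together at the start | all else is in the flask from the start; the feed brings no volume worth counting | all else is in the flask from the start; the feed brings no volume worth counting | first portion at the start, last at 30 min |
| time |  |  |  | 40 min | 40 min | 40 min | 40 min |

| run | time / min | target / % | substrate / % |
|---|---|---|---|
| oak | 2.00 | 0 | 0.6 |
| oak | 4.00 | 0 | 0 |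
| oak | 6.00 | 0.9 | 0.2 |
| oak | 12.0 | 2.1 | 0.3 |
| oak | 25.0 | 5.9 | 0.2 |
| maple | 2.00 | 0.3 | 1.7 |
| maple | 6.00 | 0.3 | 0 |
| maple | 12.0 | 1.7 | 0.6 |
| maple | 15.0 | 2.6 | 0.2 |
| maple | 25.0 | 4.3 | 0.1 |
| cedar | 2.00 | 0.6 | 0 |
| cedar | 4.00 | 0 | 0 |
| cedar | 6.00 | 0.7 | 0 |
| cedar | 12.0 | 3.5 | 0 |
| cedar | 25.0 | 7.5 | 0.4 |

(scatter of a reading: 0.5 percentage points)

- the analysis behind the earlier runs scatters by 0.5 percentage points, standard deviation

- the best flask by amount of target, in percent of the substrate charged; "all alike" if 1.5 percentage points covers them all (red / amber / grey / teal / all alike)
- amount of target at the end, in percent of the substrate charged, red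
- amount of target at the end, in percent of the substrate charged, amber
- amount of target at the end, in percent of the substrate charged, grey
- amount of target at the end, in percent of the substrate charged, teal

The bench rule says that an excess of coupling partner wins the substrate and that a slow feed does no harm. Test it by reckoning the fraction left for the partner. My own guess is that second reagent is the rival, though the earlier runs hold it at 1.5 equiv, so they cannot show this. The fraction left is then [coupling partner]/([coupling partner] + S[second reagent]), and with all else held as in these runs the target at a fixed time should follow it.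

Cedar over maple gives a ratio of 1.74 at 25.0 min, which puts the crossover charge of partner at 9.34 equiv. Dividing by the second reagent charge gives S = 6.23, the selectivity factor: what one equivalent of second reagent counts for against one of partner. With a scatter of 0.5 percentage points this is a rough reading. Oak's reading did not enter S, and the fraction carried over from maple's reading foretells oak at 5.75% against 5.9% read.

So at the opening charges of red the rival outweighs the excess, and the fraction left at that moment is 30.0%.

The feed rule meets its border in a ratio: feed time over substrate window, taken here as the 2.00 min of oak's first reading, is 15.0. Taking that same window for the fed flasks, 6.67% of a feed has entered by its end, and the mean level is 0.5 of that. The fraction left is then 1.41% in amber and 92.8% in grey. Teal's first portion gives 9.67%. These are shares, not target, but I commit to the order grey, red, teal, amber.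

The forecast differs. It names red as best, with red 10% (8.5% to 12%), amber 6.5% (4.5% to 9.5%), grey 6.5% (3% to 11%) and teal 7% (5% to 9.5%). Its ground is that “substrate must sit in a pool that turns over slowly”.

The flasks give red 11.1%, amber 0.386%, grey 20.5% and teal 3.93%, so grey makes more than the others. Side product ends at 5.25% in grey, 67.4% in red and 98.8% in amber. The fractions for the fed flasks were reckoned as means over the window, and substrate ends at 0% in grey and 0% in amber, so they can stand beside what escaped side product: grey 92.8% against 94.8%, amber 1.41% against 1.20%.

    substrate + coupling partner → intermediate A (k = 6.26 M⁻¹ min⁻¹)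
    second reagent + intermediate A → intermediate B (k = 1.62 M⁻¹ min⁻¹)
    third reagent + intermediate B → target (k = 0.749 M⁻¹ min⁻¹)
    substrate + second reagent → side product (k = 44.1 M⁻¹ min⁻¹)
    third reagent + protic impurity → quenched reagent (k = 80.2 M⁻¹ min⁻¹)

Now take the neighbour flask, grey again but with 2.50 equiv of second reagent. S puts the share lost to side product at 11.5%, up from 7.20% reckoned for grey. The neighbour gives 8.05% side product and 25.0% target.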